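## Analysis of the target

The target 14 is a flavonol: a 4H-chromen-4-one (ring A fused to the pyranone ring C) with a 4-methoxyphenyl group (ring B) on C2, hydroxyls on C3 and C5, and a 3-methylbut-2-enyl (prenyl) ether on O7. It is planar and has no stereocentre, so any stereocentre made on the way is temporary and can be carried as a racemate. The sensitive group is the prenyl aryl ether, which does not tolerate strong acid, electrophilic halogen, hydrogenation or prolonged heating; the 3-hydroxypyranone enol is also easily oxidised. The difficulty lies less in the skeleton than in the oxygen pattern: O7 must be alkylated while O3 and O5 stay free and O4' stays a methyl ether. The strategy rests on C2, C3 and C4 of ring C, which map onto C3, C2 and C1 of a 3-(4-methoxyphenyl)glycidic ester. The glycidate brings the C3 oxygen and the C4 carbonyl oxygen with it, and its benzylic carbon is the electrophilic site at which O1 is attached; O1 itself is the phenol oxygen of ring A, not a glycidate atom. Ring A is 1,3,5-trioxygenated, so C4a (ortho to the carbons bearing O1 and O5, para to the one bearing O7) is nucleophilic enough to take the carboxyl carbon as C4 under mild activation.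

## Retrosynthetic reasoning

**14 to 13 (O3–acyl bond).** The last bond cut is the ester bond at O3, which leads back to the 3-O-acetate 13. The acetate is kept to the end because it is what tells O3 apart from O7 during alkylation. Its removal needs only a mild transesterification that the prenyl ether tolerates.

**13 to 11 and 12 (O7–CH2 bond).** The prenyl group is cut off next, giving the 5,7-dihydroxy flavonol acetate 11 and the allylic bromide 12. It is introduced this late because every earlier operation (acid-mediated acylation, halogen-based dehydrogenation, hydrogenolysis) would destroy it. The forward step must alkylate O7 only; 11 secures this, since O3 is acylated, O5 is tied up in a hydrogen bond to the C4 carbonyl and O7 is the most acidic position.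

**11 to 10 (two O–benzyl bonds).** The free hydroxyls on C5 and C7 are traced back to benzyl ethers in 10. Benzyl is chosen because it survives base, acid anhydride and halogen, keeps ring A nucleophilic, and comes off under neutral conditions that leave the 3-acetate in place.

**10 to 8 (C2=C3 unsaturation).** Adding two hydrogens across C2=C3 in the retrosynthetic sense gives the flavanonol acetate 8. This moves ring closure to the saturated level, where C2 is an sp3 carbon that can carry O1 through a simple substitution. The price is two stereocentres, both of which vanish in the forward dehydrogenation through the α-iodo ketone 9, so racemic material suffices.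

**8 to 6 (C4–C4a bond).** Ring C is opened between the carbonyl carbon and ring A, giving the 3-aryloxypropanoic acid 6, activated in the flask as the mixed anhydride 7. This cut is preferred over the O1–C8a or O1–C2 bonds for three reasons. The nucleophile is a symmetrical ring activated by three oxygens. The electrophile is a plain carboxyl group. And C2, C3 and C4 arrive together with the C3 oxygen already installed, so no late oxidation at C3 is needed. The forward reaction has to acylate the arene without ionising the 4-methoxybenzylic ether.

**6 to 4 to 3 (functional group changes).** The acetate of 6 is taken back to the hydroxy acid 4 (through the transient mixed anhydride 5), and 4 to the methyl ester 3. Saponification comes before acetylation because the reverse order would cost the acetate.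

**3 to 1 and 2 (O1–C2 bond).** The benzylic ether bond is cut to give the phenol 2 and the trans-glycidate 1. Opening the epoxide at its benzylic carbon forms O1–C2 and releases the C3 hydroxyl in one operation. Attack with inversion gives the relative configuration that leads to the trans-flavanonol, although this is immaterial for 14.

## Alternatives that were turned down

**Alternative 1:** The C4a–C4 and C3–C4 bonds are both cut, giving the aryl iodide 2-iodo-1,3-bis(methoxymethoxy)-5-(3-methylbut-2-enyloxy)benzene A2, carbon monoxide and the ketone 2-(methoxymethoxy)-1-(4-methoxyphenyl)ethanone A3.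
- Forward key step: zerovalent palladium, formed from Pd(OAc)2 and Xantphos, inserts into A2, takes up CO and acylates the magnesium enolate of A3. This gives the open diketone 1-[2,6-bis(methoxymethoxy)-4-(3-methylbut-2-enyloxy)phenyl]-2-(methoxymethoxy)-3-(4-methoxyphenyl)propane-1,3-dione A1; acid would then unmask the phenols and close ring C.
- For it: it is convergent, it makes two skeletal bonds at once, it arrives directly at the flavonol oxidation level and it carries the prenyl ether from the start. On step economy and convergence it is stronger than the chosen route.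
- Against it: the iodide A2 is electron-rich and flanked by two ortho alkoxy groups, so oxidative addition and capture of the hindered aroylpalladium by the α-alkoxy enolate of A3 are both unfavourable; direct arylation and O-acylation are open side paths. More seriously, A1 reaches 14 only by acid removal of three acetal groups and acid cyclodehydration while the acid-labile prenyl aryl ether is present.
- Comparison: the chosen route is longer and linear, but it installs the prenyl group after the last acidic step and uses an unhindered, symmetrical nucleophile in its ring-forming step.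

**Alternative 2:** The O1–C8a bond is cut with fluoride as the leaving group, which leads back to the open diketone 2-(methoxymethoxy)-1-(4-methoxyphenyl)-3-(2,4,6-trifluorophenyl)propane-1,3-dione A5.
- Forward key step: K2CO3 in DMF converts A5 into its enolate. The enolate oxygen on the anisoyl carbon then displaces one of the two ortho fluorides of A5, giving 5,7-difluoro-3-(methoxymethoxy)-2-(4-methoxyphenyl)chromen-4-one A4.
- For it: the closure is an intramolecular nucleophilic aromatic substitution on a ring activated by the carbonyl and by fluorine, the two ortho fluorides of A5 are equivalent, and the product is already aromatic. As a ring closure it is more secure than an acid-mediated acylation next to a 4-methoxybenzylic ether.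
- Against it: A4 still lacks both ring A oxygens. The C7 fluoride must be replaced by the prenyl alkoxide and the C5 fluoride by a hydroxide equivalent. Nothing in A4 decides between C5 (ortho to the carbonyl) and C7 (para), and the second substitution must be forced on a ring deactivated by the first alkoxy group, under conditions that endanger the pyranone and the prenyl ether. The acetal on O3 must then be removed with acid in the presence of the prenyl ether.
- Comparison: the chosen route starts from a ring A that already carries all three oxygens, so no aryl C–O bond has to be made on it.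

**Alternative 3:** Three bonds are cut, C8a–O1, C4a–C4 and O1–C2, giving the aryne precursor 3-(methoxymethoxy)-5-(3-methylbut-2-enyloxy)-2-(trimethylsilyl)phenyl trifluoromethanesulfonate A7 and the propiolate salt cesium 3-(4-methoxyphenyl)prop-2-ynoate A8.
- Forward key step: CsF releases the aryne from A7. The carboxylate of A8 adds through oxygen at the aryne carbon meta to the acetal oxygen, the aryl anion takes the acyl group, and the phenoxide closes onto the ynone to give 5-(methoxymethoxy)-2-(4-methoxyphenyl)-7-(3-methylbut-2-enyloxy)chromen-4-one A6.
- For it: it forms the most bonds per step of any option, the alkoxy group directs the aryne addition in the required sense, ring C arrives aromatic with the prenyl ether in place, and A8 is a simple salt of an accessible propiolic acid.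
- Against it: A6 has no oxygen on C3. Electrophilic oxidants that hydroxylate a flavone at C3 through its 2,3-epoxide would attack the trisubstituted prenyl alkene first, and a metalation route needs strong base followed by oxidation and then acid to remove the acetal, again next to the prenyl ether. The phenoxide can also close in the 5-exo sense to an aurone, and A7 needs several steps of its own.
- Comparison: the chosen route forms fewer bonds in its key step, but the C3 oxygen comes from the glycidate and never has to be introduced by oxidation.

Key step: step 4

Remark: 14 is achiral, so racemic 1 is used; compounds 3 to 9 are racemic and their SMILES show one enantiomer.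

## Route

**Step 1**
Reactants: 1 methyl trans-3-(4-methoxyphenyl)glycidate (racemic, 2R*,3S*); 2 3,5-bis(benzyloxy)phenol
Product: 3 methyl (2R*,3R*)-3-[3,5-bis(benzyloxy)phenoxy]-2-hydroxy-3-(4-methoxyphenyl)propanoate
Conditions: K2CO3 (0.3 equiv), DMF, 60 °C
Reagents that add atoms: none
Why: Base-catalysed SN2 opening of the epoxide by the phenoxide at the benzylic carbon, the usual site of attack in 3-arylglycidic esters and here further activated by the 4-methoxyphenyl group. Backside attack inverts the benzylic carbon while the carbinol carbon keeps its configuration, so the trans-epoxide should give the (2R*,3R*) hydroxy ester; the alkoxide formed is protonated by more phenol, so the carbonate is needed only in substoichiometric amount.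

**Step 2**
Reactants: 3 methyl (2R*,3R*)-3-[3,5-bis(benzyloxy)phenoxy]-2-hydroxy-3-(4-methoxyphenyl)propanoate
Product: 4 (2R*,3R*)-3-[3,5-bis(benzyloxy)phenoxy]-2-hydroxy-3-(4-methoxyphenyl)propanoic acid
Conditions: LiOH·H2O (2 equiv), THF/H2O, 0 °C to rt; then 1 M HCl to pH 3, 0 °C
Reagents that add atoms: lithium hydroxide, [Li+].[OH-] (its oxygen becomes a carboxyl oxygen)
Why: Ester saponification by acyl–oxygen cleavage. The carboxylate formed resists α-deprotonation, so neither stereocentre should be disturbed and β-elimination of the aryloxide should not compete at this temperature.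

**Step 3**
Reactants: 4 (2R*,3R*)-3-[3,5-bis(benzyloxy)phenoxy]-2-hydroxy-3-(4-methoxyphenyl)propanoic acid
Product: 6 (2R*,3R*)-2-acetoxy-3-[3,5-bis(benzyloxy)phenoxy]-3-(4-methoxyphenyl)propanoic acid, via acetic mixed anhydride 5 (not isolated)
Conditions: Ac2O (3 equiv), pyridine, DMAP (cat.), CH2Cl2, 0 °C to rt; then H2O, THF, rt
Reagents that add atoms: acetic anhydride, CC(=O)OC(C)=O; water, O (in the hydrolysis of 5)
Why: DMAP-catalysed O-acetylation of the secondary alcohol. The carboxyl group is converted at the same time into the mixed anhydride 5, which the aqueous treatment hydrolyses back to the acid while the alkyl acetate survives.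

**Step 4**
Reactants: 6 (2R*,3R*)-2-acetoxy-3-[3,5-bis(benzyloxy)phenoxy]-3-(4-methoxyphenyl)propanoic acid
Product: 8 racemic trans-3-acetoxy-5,7-bis(benzyloxy)-2-(4-methoxyphenyl)chroman-4-one, via trifluoroacetic mixed anhydride 7 (not isolated)
Conditions: (CF3CO)2O (2 equiv), CH2Cl2, 0 °C to rt
Reagents that add atoms: none
Why: Acid 6 and (CF3CO)2O should form the mixed anhydride 7, in which trifluoroacetate is the leaving group, so the non-fluorinated acyl carbon is the electrophile (as the anhydride or as the acylium ion pair it ionises to). The ring carbon ortho to the ether oxygen, which is also ortho to one benzyloxy group and para to the other, attacks this carbon; loss of a proton from the arenium ion and of trifluoroacetate forms C4–C4a and closes ring C. The closest known reaction is the intramolecular Friedel–Crafts acylation of 3-aryloxypropanoic acids to chroman-4-ones under (CF3CO)2O or polyphosphoric acid, which is especially easy with 3,5-dialkoxyphenyl ethers. Ring C closes in the 6-exo-trig mode at the acyl carbon, the C=O bond lying outside the new ring. No stereocentre is made: C2 and C3 come from 6, and if C3 enolises next to the new ketone the trans isomer, with both substituents equatorial, is the one favoured at equilibrium. Regioselectivity is not at issue, because the two ortho carbons are equivalent through the symmetry of the 3,5-bis(benzyloxy)phenoxy group and the para carbon cannot reach the acyl carbon. The selectivity needed is acylation without ionisation of the 4-methoxybenzylic C–O bond or of the benzyl ethers; the absence of a Lewis acid, the low temperature and the electron-withdrawing acetoxy and acyl groups on the adjacent carbon, which destabilise a benzylic cation, should secure it.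

**Step 5**
Reactants: 8 racemic trans-3-acetoxy-5,7-bis(benzyloxy)-2-(4-methoxyphenyl)chroman-4-one
Product: 10 3-acetoxy-5,7-bis(benzyloxy)-2-(4-methoxyphenyl)chromen-4-one, via 3-iodo ketone 9 (not isolated)
Conditions: I2 (1.2 equiv), pyridine, 90 °C
Reagents that add atoms: none
Why: Flavanone-to-flavone dehydrogenation by α-iodination and dehydroiodination, a standard method for flavanones and flavanonols. The enol of 8 should be iodinated at C3 to give 9, and pyridine then removes HI across C2–C3, driven by formation of the conjugated pyranone; both stereocentres disappear.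

**Step 6**
Reactants: 10 3-acetoxy-5,7-bis(benzyloxy)-2-(4-methoxyphenyl)chromen-4-one
Product: 11 3-acetoxy-5,7-dihydroxy-2-(4-methoxyphenyl)chromen-4-one
Conditions: H2 (1 atm), 10% Pd/C, EtOAc/THF, rt
Reagents that add atoms: none
Why: Hydrogenolysis of the two benzyl aryl ethers. The tetrasubstituted C2=C3 bond of the pyranone, the enol acetate and the methyl ether should not be reduced at atmospheric pressure and room temperature, and the neutral aprotic medium leaves the acetate on O3.

**Step 7**
Reactants: 11 3-acetoxy-5,7-dihydroxy-2-(4-methoxyphenyl)chromen-4-one; 12 prenyl bromide (1-bromo-3-methylbut-2-ene)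
Product: 13 3-acetoxy-5-hydroxy-2-(4-methoxyphenyl)-7-(3-methylbut-2-enyloxy)chromen-4-one
Conditions: K2CO3 (1.1 equiv), 12 (1.1 equiv), dry acetone, rt
Reagents that add atoms: prenyl bromide (12), CC(C)=CCBr
Why: Williamson etherification by SN2 at the primary allylic carbon. The 7-hydroxyl, para to the C4 carbonyl, is the most acidic; the 5-hydroxyl is held in a hydrogen bond to that carbonyl and O3 is blocked as the acetate, so one equivalent of base and bromide should alkylate O7 only.

**Step 8**
Reactants: 13 3-acetoxy-5-hydroxy-2-(4-methoxyphenyl)-7-(3-methylbut-2-enyloxy)chromen-4-one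
Product: 14 3,5-dihydroxy-2-(4-methoxyphenyl)-7-(3-methylbut-2-enyloxy)chromen-4-one
Conditions: K2CO3 (cat.), MeOH/THF, 0 °C to rt; aq. NH4Cl
Reagents that add atoms: none
Why: Base-catalysed transesterification of the enol acetate, which is by far the best acyl donor in the molecule. The prenyl ether and the methyl ether are inert to carbonate in methanol.

## Compound list

1 | methyl trans-3-(4-methoxyphenyl)glycidate (racemic, one enantiomer drawn) | COc1ccc([C@H]2[C@@H](O2)C(=O)OC)cc1 | starting material
2 | 3,5-bis(benzyloxy)phenol | Oc1cc(OCc2ccccc2)cc(OCc2ccccc2)c1 | starting material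
3 | methyl (2R*,3R*)-3-[3,5-bis(benzyloxy)phenoxy]-2-hydroxy-3-(4-methoxyphenyl)propanoate (racemic, one enantiomer drawn) | COc1ccc([C@@H](Oc2cc(OCc3ccccc3)cc(OCc3ccccc3)c2)[C@@H](O)C(=O)OC)cc1 | intermediate
4 | (2R*,3R*)-3-[3,5-bis(benzyloxy)phenoxy]-2-hydroxy-3-(4-methoxyphenyl)propanoic acid (racemic, one enantiomer drawn) | COc1ccc([C@@H](Oc2cc(OCc3ccccc3)cc(OCc3ccccc3)c2)[C@@H](O)C(=O)O)cc1 | intermediate
5 | acetic (2R*,3R*)-2-acetoxy-3-[3,5-bis(benzyloxy)phenoxy]-3-(4-methoxyphenyl)propanoic anhydride (racemic, one enantiomer drawn; not isolated) | COc1ccc([C@@H](Oc2cc(OCc3ccccc3)cc(OCc3ccccc3)c2)[C@@H](OC(C)=O)C(=O)OC(C)=O)cc1 | intermediate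
6 | (2R*,3R*)-2-acetoxy-3-[3,5-bis(benzyloxy)phenoxy]-3-(4-methoxyphenyl)propanoic acid (racemic, one enantiomer drawn) | COc1ccc([C@@H](Oc2cc(OCc3ccccc3)cc(OCc3ccccc3)c2)[C@@H](OC(C)=O)C(=O)O)cc1 | intermediate
7 | (2R*,3R*)-2-acetoxy-3-[3,5-bis(benzyloxy)phenoxy]-3-(4-methoxyphenyl)propanoic trifluoroacetic anhydride (racemic, one enantiomer drawn; not isolated) | COc1ccc([C@@H](Oc2cc(OCc3ccccc3)cc(OCc3ccccc3)c2)[C@@H](OC(C)=O)C(=O)OC(=O)C(F)(F)F)cc1 | intermediate
8 | trans-3-acetoxy-5,7-bis(benzyloxy)-2-(4-methoxyphenyl)chroman-4-one (racemic, 2R*,3R*, one enantiomer drawn) | COc1ccc([C@H]2Oc3cc(OCc4ccccc4)cc(OCc4ccccc4)c3C(=O)[C@@H]2OC(C)=O)cc1 | intermediate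
9 | 3-acetoxy-5,7-bis(benzyloxy)-3-iodo-2-(4-methoxyphenyl)chroman-4-one (racemic, configuration at C3 not defined; not isolated) | COc1ccc([C@H]2Oc3cc(OCc4ccccc4)cc(OCc4ccccc4)c3C(=O)C2(I)OC(C)=O)cc1 | intermediate
10 | 3-acetoxy-5,7-bis(benzyloxy)-2-(4-methoxyphenyl)chromen-4-one | COc1ccc(-c2oc3cc(OCc4ccccc4)cc(OCc4ccccc4)c3c(=O)c2OC(C)=O)cc1 | intermediate
11 | 3-acetoxy-5,7-dihydroxy-2-(4-methoxyphenyl)chromen-4-one | COc1ccc(-c2oc3cc(O)cc(O)c3c(=O)c2OC(C)=O)cc1 | intermediate
12 | prenyl bromide (1-bromo-3-methylbut-2-ene) | CC(C)=CCBr | starting material
13 | 3-acetoxy-5-hydroxy-2-(4-methoxyphenyl)-7-(3-methylbut-2-enyloxy)chromen-4-one | COc1ccc(-c2oc3cc(OCC=C(C)C)cc(O)c3c(=O)c2OC(C)=O)cc1 | intermediate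
14 | 3,5-dihydroxy-2-(4-methoxyphenyl)-7-(3-methylbut-2-enyloxy)chromen-4-one | COc1ccc(-c2oc3cc(OCC=C(C)C)cc(O)c3c(=O)c2O)cc1 | target

## Step count and least certain steps

Total step count: 8. Longest linear sequence: 8 steps (from 1 and 2 to 14).

**Step 4 (key step).** The most likely failure is ionisation of the 4-methoxybenzylic aryl ether by the trifluoroacetic acid set free, before the ring has closed. This would lead to loss of the phenol and elimination towards a cinnamate. A second possibility is competing trifluoroacetylation of the electron-rich ring. The fallback changes the order of bond formation: ring A is acylated intermolecularly first, ring C is closed through O1–C2, and O3 is introduced by oxidation. It sets out from 2 and rejoins the route at 10. Friedel–Crafts acetylation of 2 ortho to the free hydroxyl (Ac2O, BF3·OEt2) would give 1-[2,4-bis(benzyloxy)-6-hydroxyphenyl]ethanone F1. Claisen–Schmidt condensation with 4-methoxybenzaldehyde (KOH, EtOH) would give (E)-1-[2,4-bis(benzyloxy)-6-hydroxyphenyl]-3-(4-methoxyphenyl)prop-2-en-1-one F2. Oxidative cyclisation (I2 cat., DMSO, 120 °C) would give 5,7-bis(benzyloxy)-2-(4-methoxyphenyl)chromen-4-one F3. Epoxidation of C2=C3 with dimethyldioxirane would give 5,7-bis(benzyloxy)-2,3-epoxy-2-(4-methoxyphenyl)chroman-4-one F4, which a trace of TsOH should open to 5,7-bis(benzyloxy)-3-hydroxy-2-(4-methoxyphenyl)chromen-4-one F5. Acetylation (Ac2O, pyridine) then gives 10.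

**Step 1.** The phenoxide is ambident and the benzylic carbon has cation character, so alkylation through a ring carbon, or opening with loss of regiocontrol, may compete with O-alkylation. The fallback replaces the basic epoxide opening by a redox condensation on a diol under neutral conditions. It sets out from 2 and rejoins the route at 3, with commercial methyl (E)-3-(4-methoxyphenyl)prop-2-enoate F6 taking the place of 1. Syn-dihydroxylation of the alkene (OsO4 cat., N-methylmorpholine N-oxide, acetone/H2O, rt) would give racemic methyl (2R*,3S*)-2,3-dihydroxy-3-(4-methoxyphenyl)propanoate F7. A Mitsunobu reaction of this diol with 2 (PPh3, diisopropyl azodicarboxylate, THF, 0 °C) should then etherify the more reactive benzylic β-hydroxyl with inversion, as is usual for 2,3-dihydroxy esters. This gives 3 with the same relative configuration as the epoxide opening. Partial loss of configuration at the benzylic carbon would do no harm, because both stereocentres are removed in step 5.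

**Step 5.** In hot pyridine the flavanonol acetate may open to the chalcone by retro-oxa-Michael reaction, with migration or loss of the acetyl group, or ring A may be iodinated, before iodination at C3 and elimination are complete. The fallback oxidises the C3 carbinol instead of dehydrogenating across C2–C3; it sets out from 8 and rejoins at 10. Acid methanolysis of the acetate (HCl in MeOH/CH2Cl2, rt) would give trans-5,7-bis(benzyloxy)-3-hydroxy-2-(4-methoxyphenyl)chroman-4-one F8. Oxidation of its secondary alcohol (Dess–Martin periodinane, CH2Cl2) would give 5,7-bis(benzyloxy)-2-(4-methoxyphenyl)chromane-3,4-dione F9, which should tautomerise through its acidic C2–H to the flavonol F5 described under step 4. Acetylation (Ac2O, pyridine) gives 10.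

**Step 7.** The carbonate may cleave or shift the enol acetate, after which O3 would be alkylated as well; over-alkylation at O5 or C-prenylation of ring A is also possible. The fallback avoids base altogether: a Mitsunobu etherification of 11 with 3-methylbut-2-en-1-ol (PPh3, diisopropyl azodicarboxylate, THF, 0 °C) should engage only the most acidic, non-chelated 7-hydroxyl. It sets out from 11 and arrives directly at 13 without any new intermediate.

## Further compounds

F1 | step 4 | 1-[2,4-bis(benzyloxy)-6-hydroxyphenyl]ethanone | CC(=O)c1c(O)cc(OCc2ccccc2)cc1OCc1ccccc1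
F2 | step 4 | (E)-1-[2,4-bis(benzyloxy)-6-hydroxyphenyl]-3-(4-methoxyphenyl)prop-2-en-1-one | COc1ccc(/C=C/C(=O)c2c(O)cc(OCc3ccccc3)cc2OCc2ccccc2)cc1
F3 | step 4 | 5,7-bis(benzyloxy)-2-(4-methoxyphenyl)chromen-4-one | COc1ccc(-c2cc(=O)c3c(OCc4ccccc4)cc(OCc4ccccc4)cc3o2)cc1
F4 | step 4 | 5,7-bis(benzyloxy)-2,3-epoxy-2-(4-methoxyphenyl)chroman-4-one (racemic) | COc1ccc(C23Oc4cc(OCc5ccccc5)cc(OCc5ccccc5)c4C(=O)C2O3)cc1
F5 | step 4 | 5,7-bis(benzyloxy)-3-hydroxy-2-(4-methoxyphenyl)chromen-4-one | COc1ccc(-c2oc3cc(OCc4ccccc4)cc(OCc4ccccc4)c3c(=O)c2O)cc1
F6 | step 1 | methyl (E)-3-(4-methoxyphenyl)prop-2-enoate | COC(=O)/C=C/c1ccc(OC)cc1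
F7 | step 1 | methyl (2R*,3S*)-2,3-dihydroxy-3-(4-methoxyphenyl)propanoate (racemic, one enantiomer drawn) | COc1ccc([C@H](O)[C@@H](O)C(=O)OC)cc1
F8 | step 5 | trans-5,7-bis(benzyloxy)-3-hydroxy-2-(4-methoxyphenyl)chroman-4-one (racemic, one enantiomer drawn) | COc1ccc([C@H]2Oc3cc(OCc4ccccc4)cc(OCc4ccccc4)c3C(=O)[C@@H]2O)cc1
F9 | step 5 | 5,7-bis(benzyloxy)-2-(4-methoxyphenyl)chromane-3,4-dione (racemic) | COc1ccc(C2Oc3cc(OCc4ccccc4)cc(OCc4ccccc4)c3C(=O)C2=O)cc1
F0 | step 7 | none | none
A1 | alternative 1 | 1-[2,6-bis(methoxymethoxy)-4-(3-methylbut-2-enyloxy)phenyl]-2-(methoxymethoxy)-3-(4-methoxyphenyl)propane-1,3-dione (racemic, enolisable) | COCOc1cc(OCC=C(C)C)cc(OCOC)c1C(=O)C(OCOC)C(=O)c1ccc(OC)cc1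
A2 | alternative 1 | 2-iodo-1,3-bis(methoxymethoxy)-5-(3-methylbut-2-enyloxy)benzene | COCOc1cc(OCC=C(C)C)cc(OCOC)c1I
A3 | alternative 1 | 2-(methoxymethoxy)-1-(4-methoxyphenyl)ethanone | COCOCC(=O)c1ccc(OC)cc1
A4 | alternative 2 | 5,7-difluoro-3-(methoxymethoxy)-2-(4-methoxyphenyl)chromen-4-one | COCOc1c(-c2ccc(OC)cc2)oc2cc(F)cc(F)c2c1=O
A5 | alternative 2 | 2-(methoxymethoxy)-1-(4-methoxyphenyl)-3-(2,4,6-trifluorophenyl)propane-1,3-dione (racemic, enolisable) | COCOC(C(=O)c1ccc(OC)cc1)C(=O)c1c(F)cc(F)cc1F
A6 | alternative 3 | 5-(methoxymethoxy)-2-(4-methoxyphenyl)-7-(3-methylbut-2-enyloxy)chromen-4-one | COCOc1cc(OCC=C(C)C)cc2oc(-c3ccc(OC)cc3)cc(=O)c12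
A7 | alternative 3 | 3-(methoxymethoxy)-5-(3-methylbut-2-enyloxy)-2-(trimethylsilyl)phenyl trifluoromethanesulfonate | C[Si](C)(C)c1c(OCOC)cc(OCC=C(C)C)cc1OS(=O)(=O)C(F)(F)F
A8 | alternative 3 | cesium 3-(4-methoxyphenyl)prop-2-ynoate | [Cs+].[O-]C(=O)C#Cc1ccc(OC)cc1
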